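The ten-membered carbocycle is disconnected between C9 and C10, the vicinal carbinols (C9 secondary and acylated, C10 tertiary with methyl), both of which can arise from carbonyl carbons. Reductive coupling of a C9 aldehyde with a C10 methyl ketone by SmI2 closes the ring, forms C9–C10 and sets both carbinol centres in one operation. The open-chain precursor already holds C4–C8 with their stereocentres, PMB on O8 beside the aldehyde, the C11=C13 methylene with C12 as a silyl ether, and C5 as a silyl-protected carbinol, so that only the two reacting carbonyl groups are present. The C8,12-lactone ring and the C5 ketone follow afterwards.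

Key step: step 21

Remark on numbering: locants are those of the germacrane skeleton (ring C1–C10, lactone carbons C11–C13, C14 on C10, C15 on C4). The CIP letter at C7 changes with the protecting groups although its geometry stays the same.

Remark on the precursor design: C5 is carried as a TES-protected carbinol of (R) configuration and oxidised after ring closure. A ketal between the C4 methine and the oxygenated C6 would be hard to form and would need strong acid beside the tertiary C10 carbinol at the end. O12 carries TBS, so only one PMB ether is present in step 16. The acetal carbon of 28 and 29 and the lactol carbon of 39 are epimer mixtures of no consequence.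

Step 1
Reactants: 1 prop-2-yn-1-ol; 2 5-bromopent-1-ene
Product: 4 oct-7-en-2-yn-1-ol, via dilithiated prop-2-yn-1-ol 3 (not isolated)
Conditions: n-BuLi (2.1 equiv), THF/DMPU, −78 → −20 °C; then 2, −20 °C → rt; H2O
Reagents that add atoms: none
Why: Acetylide alkylation (SN2 on a primary bromide); the alkynyl carbon of the dianion is the stronger nucleophile, so C-alkylation should prevail over O-alkylation.

Step 2
Reactants: 4 oct-7-en-2-yn-1-ol
Product: 5 (2Z)-octa-2,7-dien-1-ol
Conditions: H2 (1 atm, stopped at 1 equiv), Pd/CaCO3 poisoned with Pb(OAc)2, quinoline, EtOAc/hexane, 0 °C → rt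
Reagents that add atoms: none
Why: Lindlar semi-hydrogenation; the alkyne binds the poisoned palladium surface far more strongly than the isolated terminal alkene, and syn addition of hydrogen should give the Z allylic alcohol.

Step 3
Reactants: 5 (2Z)-octa-2,7-dien-1-ol
Product: 6 [(2S,3R)-3-(pent-4-en-1-yl)oxiran-2-yl]methanol
Conditions: Ti(OiPr)4 (20 mol %), L-(+)-diethyl tartrate (24 mol %), t-BuOOH (2 equiv), 4 Å MS, CH2Cl2, −20 °C
Reagents that add atoms: tert-butyl hydroperoxide, CC(C)(C)OO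
Why: Katsuki–Sharpless asymmetric epoxidation, selective for the allylic alcohol double bond; the L-(+)-tartrate complex delivers oxygen to the face that gives the (2S,3R) cis-epoxide, and any minor enantiomer would be removed as a diastereomer after step 11.

Step 4
Reactants: 6 [(2S,3R)-3-(pent-4-en-1-yl)oxiran-2-yl]methanol
Product: 7 (2R,3S)-3-methyloct-7-ene-1,2-diol
Conditions: AlMe3 (3 equiv), hexane/CH2Cl2, 0 °C → rt; aq. potassium sodium tartrate
Reagents that add atoms: trimethylaluminium, C[Al](C)C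
Why: Methyl transfer from the aluminium alkoxide of a 2,3-epoxy alcohol opens the epoxide at the carbon remote from the carbinol with inversion, which sets C4 (S) and leaves the future C5 carbinol (R) untouched.

Step 5
Reactants: 7 (2R,3S)-3-methyloct-7-ene-1,2-diol
Product: 8 (2R,3S)-3-methyl-1,2-bis(triethylsilyloxy)oct-7-ene
Conditions: TESCl (2.5 equiv), imidazole, DMAP (cat.), CH2Cl2, 0 °C → rt
Reagents that add atoms: chlorotriethylsilane, CC[Si](CC)(CC)Cl
Why: Routine bis-silylation of a 1,2-diol; no stereocentre is touched.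

Step 6
Reactants: 8 (2R,3S)-3-methyl-1,2-bis(triethylsilyloxy)oct-7-ene
Product: 9 (2R,3S)-3-methyl-2-(triethylsilyloxy)oct-7-enal
Conditions: (COCl)2, DMSO, CH2Cl2, −78 → −30 °C; then Et3N, −78 °C → rt
Reagents that add atoms: none
Why: Swern oxidation applied directly to a silyl ether; the primary TES ether is cleaved and oxidised to the aldehyde while the secondary TES ether survives, and the low temperature should prevent epimerisation of the α-silyloxy aldehyde.

Step 7
Reactants: 10 4-methyl hydrogen 2-methylidenebutanedioate (monomethyl itaconate)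
Product: 12 methyl 3-(hydroxymethyl)but-3-enoate, via mixed isobutyl carbonic anhydride 11 (not isolated)
Conditions: i-BuOCOCl, N-methylmorpholine, THF, −15 °C; then NaBH4, H2O, −15 → 0 °C
Reagents that add atoms: none
Why: Chemoselective reduction of a carboxylic acid through its mixed carbonic anhydride; borohydride attacks the activated acyl carbon and leaves the methyl ester alone, giving the primary allylic alcohol (future C12).

Step 8
Reactants: 12 methyl 3-(hydroxymethyl)but-3-enoate
Product: 13 methyl 3-{[(tert-butyldimethylsilyl)oxy]methyl}but-3-enoate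
Conditions: TBSCl, imidazole, DMF, 0 °C → rt
Reagents that add atoms: tert-butyldimethylsilyl chloride, CC(C)(C)[Si](C)(C)Cl
Why: Routine silylation of a primary alcohol, which also blocks lactonisation onto the ester.

Step 9
Reactants: 13 methyl 3-{[(tert-butyldimethylsilyl)oxy]methyl}but-3-enoate
Product: 14 3-{[(tert-butyldimethylsilyl)oxy]methyl}but-3-enoic acid
Conditions: LiOH, THF/H2O, 0 °C; dilute HCl to pH 4 at 0 °C
Reagents that add atoms: lithium hydroxide, [Li+].[OH-]
Why: Ester saponification; at 0 °C the carboxylate forms before the β,γ-double bond can move into conjugation.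

Step 10
Reactants: 14 3-{[(tert-butyldimethylsilyl)oxy]methyl}but-3-enoic acid; 15 (4S)-4-benzyl-1,3-oxazolidin-2-one
Product: 17 (4S)-4-benzyl-3-(3-{[(tert-butyldimethylsilyl)oxy]methyl}but-3-enoyl)-1,3-oxazolidin-2-one, via mixed pivalic anhydride 16 (not isolated)
Conditions: PivCl, Et3N, THF, −20 °C; then LiCl, 15, −20 °C → rt
Reagents that add atoms: none
Why: N-acylation of the oxazolidinone through the mixed pivalic anhydride under LiCl/amine activation, mild enough to keep the double bond out of conjugation.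

Step 11
Reactants: 17 (4S)-4-benzyl-3-(3-{[(tert-butyldimethylsilyl)oxy]methyl}but-3-enoyl)-1,3-oxazolidin-2-one; 9 (2R,3S)-3-methyl-2-(triethylsilyloxy)oct-7-enal
Product: 19 (4S)-4-benzyl-3-[(2S,3S,4R,5S)-2-{3-[(tert-butyldimethylsilyl)oxy]prop-1-en-2-yl}-3-hydroxy-5-methyl-4-(triethylsilyloxy)dec-9-enoyl]-1,3-oxazolidin-2-one, via Z-dibutylboron enolate 18 (not isolated)
Conditions: Bu2BOTf, i-Pr2NEt, CH2Cl2, −78 → 0 °C; 9, −78 → 0 °C; pH 7 buffer, MeOH, 30 % H2O2, 0 °C
Reagents that add atoms: none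
Why: Evans syn-aldol; the Z-boron enolate reacts at its α-carbon through a chair transition state in which the (S)-benzyl auxiliary fixes C7 and C6 (6,7-syn, 6S), and the (5R) silyloxy centre of the aldehyde reinforces this sense (dipole-minimised, 5,6-anti), so the case is matched.

Step 12
Reactants: 19 aldol adduct
Product: 20 (2S,3S,4R,5S)-2-{3-[(tert-butyldimethylsilyl)oxy]prop-1-en-2-yl}-3-hydroxy-N-methoxy-N,5-dimethyl-4-(triethylsilyloxy)dec-9-enamide
Conditions: MeNH(OMe)·HCl, AlMe3, THF, −20 → 0 °C; aq. potassium sodium tartrate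
Reagents that add atoms: N,O-dimethylhydroxylamine hydrochloride, CNOC.Cl
Why: Aluminium amide transamination of the N-acyl oxazolidinone to the Weinreb amide, assisted by the free β-hydroxyl; the auxiliary is released for recovery.

Step 13
Reactants: 21 tributyl(iodomethyl)stannane; 22 (4-methoxyphenyl)methanol
Product: 23 tributyl{[(4-methoxybenzyl)oxy]methyl}stannane
Conditions: NaH, THF/DMF, 0 °C → rt
Reagents that add atoms: none
Why: Williamson ether synthesis on the primary iodide; this provides the C9 unit as a hydroxymethyl anion equivalent.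

Step 14
Reactants: 20 Weinreb amide; 23 tributyl{[(4-methoxybenzyl)oxy]methyl}stannane
Product: 25 (4S,5R,6S,7S)-C8 ketone (germacrane locants), 9-[(4-methoxybenzyl)oxy]-6-hydroxy-5-(triethylsilyloxy)-12-[(tert-butyldimethylsilyl)oxy] chain ending in the C10=C14 vinyl group, via [(4-methoxybenzyl)oxy]methyllithium 24 (not isolated)
Conditions: 23 (3.5 equiv), n-BuLi (3.3 equiv), THF, −78 °C; then 20, −78 °C; pH 7 buffer at −78 °C
Reagents that add atoms: none
Why: Tin–lithium exchange gives the α-alkoxymethyllithium, which adds once to the Weinreb amide (stable chelated tetrahedral intermediate, one equivalent being spent on the hydroxyl) to give the α-alkoxy ketone on buffered quench.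

Step 15
Reactants: 25 β-hydroxy ketone
Product: 27 (4S,5R,6S,7R,8R)-6,8-diol with 9-O-PMB, 5-O-TES and 12-O-TBS, via diethylboron chelate 26 (not isolated)
Conditions: Et2BOMe, THF/MeOH 4:1, −78 °C; NaBH4, −78 °C; then pH 7 buffer, 30 % H2O2, 0 °C
Reagents that add atoms: none
Why: Narasaka–Prasad reduction; the boron chelate of the β-hydroxy ketone takes hydride axially on the face opposite the axial C7 substituent, which should give the 6,8-syn diol and set C8 (R), completing the all-syn C6–C7–C8 triad.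

Step 16
Reactants: 27 6,8-diol
Product: 28 (4S,5R,6S,7S,8R)-8,9-O-(4-methoxybenzylidene) acetal (2-aryl-1,3-dioxolane) with free 6-OH
Conditions: DDQ (1.2 equiv), 4 Å MS, CH2Cl2, −10 → 0 °C
Reagents that add atoms: none
Why: Oxidation of the PMB ether by DDQ without water gives an oxocarbenium ion that is trapped by the neighbouring C8 hydroxyl (five-membered acetal, favoured over the seven-membered one with O6), so O6 alone stays free.

Step 17
Reactants: 28 hydroxy acetal
Product: 29 (4S,5R,6S,7R,8R)-6-O-TBS ether of 28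
Conditions: TBSOTf, 2,6-lutidine, CH2Cl2, −78 → 0 °C
Reagents that add atoms: tert-butyldimethylsilyl trifluoromethanesulfonate, CC(C)(C)[Si](C)(C)OS(=O)(=O)C(F)(F)F
Why: Silylation of the hindered secondary C6 alcohol with the silyl triflate; the hindered base keeps the acetal intact.

Step 18
Reactants: 29 silylated acetal
Product: 30 (4S,5R,6S,7R,8R)-C9 primary alcohol with 8-O-PMB, 6-O-TBS, 5-O-TES and 12-O-TBS
Conditions: i-Bu2AlH (DIBAL-H), CH2Cl2, −78 → 0 °C; aq. potassium sodium tartrate
Reagents that add atoms: none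
Why: Reductive opening of the 4-methoxybenzylidene acetal; aluminium binds the less hindered primary oxygen and hydride cleaves that C–O bond, leaving PMB on O8 and the C9 alcohol free.

Step 19
Reactants: 30 primary alcohol
Product: 31 (4S,5R,6S,7R,8R)-C10 methyl ketone with free C9 alcohol
Conditions: PdCl2 (15 mol %), Cu(OAc)2 (30 mol %), O2 (1 atm), DMA/H2O 7:1, rt
Reagents that add atoms: water, O
Why: Tsuji–Wacker oxidation; the monosubstituted C10=C14 alkene reacts in preference to the 1,1-disubstituted C11=C13 alkene and Markovnikov hydroxypalladation gives the methyl ketone, the acetate co-catalyst keeping the medium mild for the silyl ethers.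

Step 20
Reactants: 31 hydroxy ketone
Product: 32 (4S,5R,6S,7R,8R)-C9 aldehyde / C10 methyl ketone (open-chain precursor)
Conditions: Dess–Martin periodinane, NaHCO3, CH2Cl2, 0 °C → rt
Reagents that add atoms: none
Why: Dess–Martin oxidation of the primary alcohol under buffered conditions, which should not epimerise the α-alkoxy aldehyde at C8; the product is used at once.

Step 21
Reactants: 32 keto-aldehyde
Product: 33 (4S,5R,6S,7R,8R,9S,10R)-6-(tert-butyldimethylsilyloxy)-7-{3-[(tert-butyldimethylsilyl)oxy]prop-1-en-2-yl}-8-[(4-methoxybenzyl)oxy]-4,10-dimethyl-5-(triethylsilyloxy)cyclodecane-9,10-diol (germacrane locants)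
Conditions: SmI2 (3.5 equiv, 0.1 M in THF), THF, −78 → 0 °C, 32 added over 6 h by syringe pump (final 2 mM); aq. NaHCO3
Reagents that add atoms: none
Why: Electron transfer from divalent samarium to the aldehyde, the more easily reduced carbonyl, gives a C9 ketyl on trivalent samarium that adds to the samarium-bound C10 ketone carbon, and a second electron gives the cyclic samarium diolate, protonated on work-up (intramolecular ketone–aldehyde pinacol coupling, known for samarium- and titanium-mediated closures of medium and large rings). The ten-membered ring closes in a 10-exo-trig sense, the C9 radical attacking the carbonyl carbon C10 while the C=O bond stays outside the ring. C9 is controlled by C8: the ketyl oxygen and the O8 ether bind the same samarium in a five-membered chelate, the ketone approaches the face away from C7, and O9 should end syn to O8 in the open-chain sense, that is trans across the ring. C10 is controlled by the samarium bridge, which holds O9 and O10 syn-clinal with the methyl group anti to C8 and the chain arm gauche, the arrangement that leads to the cis-diol. The step needs ring closure over simple reduction or dimerisation, secured by slow addition at high dilution without HMPA or a strong proton donor, and it needs exactly two reducible groups, secured by C5 being a silyl ether and C12 an allylic ether instead of an acrylate.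

Step 22
Reactants: 33 diol; 34 3-methylbutanoyl chloride
Product: 35 (4S,5R,6S,7R,8R,9S,10R)-9-O-(3-methylbutanoyl) ester of 33
Conditions: 34, pyridine, DMAP (cat.), CH2Cl2, 0 °C → rt
Reagents that add atoms: none
Why: DMAP-catalysed acylation; the secondary C9 hydroxyl reacts while the tertiary C10 hydroxyl is inert.

Step 23
Reactants: 35 isovalerate
Product: 36 (4S,5R,6S,7R,8R,9S,10R)-5,12-diol (6-O-TBS and 8-O-PMB retained)
Conditions: CSA (0.2 equiv), MeOH/CH2Cl2 1:1, 0 °C
Reagents that add atoms: none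
Why: Acid-catalysed methanolysis of silyl ethers; the secondary TES ether and the primary allylic TBS ether are cleaved, whereas the hindered secondary TBS ether on O6 and the PMB ether should survive.

Step 24
Reactants: 36 5,12-diol
Product: 37 (4S,6S,7R,8R,9S,10R)-C5 ketone / C12 enal
Conditions: Dess–Martin periodinane (3 equiv), NaHCO3, CH2Cl2, 0 °C → rt
Reagents that add atoms: none
Why: Dess–Martin oxidation of both hydroxyls in one operation (C5 to the ketone, C12 to the 2-substituted acrolein); the tertiary C10 alcohol cannot be oxidised and the buffer protects C4.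

Step 25
Reactants: 37 keto-enal
Product: 39 (4S,6S,7R,8R,9S,10R)-C8,12-lactol, via hydroxy enal 38 (not isolated)
Conditions: DDQ (1.5 equiv), CH2Cl2/pH 7 buffer 10:1, 0 °C → rt
Reagents that add atoms: none
Why: Oxidative cleavage of the PMB ether; the freed C8 hydroxyl adds to the C12 aldehyde to give the five-membered lactol fused at C7–C8.

Step 26
Reactants: 39 lactol
Product: 40 (4S,6S,7R,8R,9S,10R)-6-O-TBS ether of the target lactone
Conditions: TEMPO (0.2 equiv), PhI(OAc)2 (1.5 equiv), CH2Cl2, rt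
Reagents that add atoms: none
Why: Oxoammonium oxidation of the lactol to the α-methylene-γ-butyrolactone; no other oxidisable hydroxyl is free.

Step 27
Reactants: 40 silyl ether
Product: 41 target, (4S,6S,7S,8R,9S,10R)
Conditions: HF·pyridine, pyridine, THF, 0 °C → rt
Reagents that add atoms: none
Why: Fluoride-mediated desilylation under buffered, weakly acidic conditions that should spare the methylene lactone, the ester, the α-ketol and the tertiary alcohol.

Compound list
1 | prop-2-yn-1-ol | C#CCO | starting material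
2 | 5-bromopent-1-ene | C=CCCCBr | starting material
3 | dilithiated prop-2-yn-1-ol | [Li]C#CCO[Li] | intermediate
4 | oct-7-en-2-yn-1-ol | OCC#CCCCC=C | intermediate
5 | (2Z)-octa-2,7-dien-1-ol | OC/C=C\CCCC=C | intermediate
6 | [(2S,3R)-3-(pent-4-en-1-yl)oxiran-2-yl]methanol | OC[C@@H]1O[C@@H]1CCCC=C | intermediate
7 | (2R,3S)-3-methyloct-7-ene-1,2-diol | OC[C@H](O)[C@@H](C)CCCC=C | intermediate
8 | (2R,3S)-3-methyl-1,2-bis(triethylsilyloxy)oct-7-ene | CC[Si](CC)(CC)OC[C@H](O[Si](CC)(CC)CC)[C@@H](C)CCCC=C | intermediate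
9 | (2R,3S)-3-methyl-2-(triethylsilyloxy)oct-7-enal | O=C[C@H](O[Si](CC)(CC)CC)[C@@H](C)CCCC=C | intermediate
10 | 4-methyl hydrogen 2-methylidenebutanedioate (monomethyl itaconate) | C=C(CC(=O)OC)C(=O)O | starting material
11 | mixed isobutyl carbonic anhydride of 10 | C=C(CC(=O)OC)C(=O)OC(=O)OCC(C)C | intermediate
12 | methyl 3-(hydroxymethyl)but-3-enoate | C=C(CO)CC(=O)OC | intermediate
13 | methyl 3-{[(tert-butyldimethylsilyl)oxy]methyl}but-3-enoate | C=C(CO[Si](C)(C)C(C)(C)C)CC(=O)OC | intermediate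
14 | 3-{[(tert-butyldimethylsilyl)oxy]methyl}but-3-enoic acid | C=C(CO[Si](C)(C)C(C)(C)C)CC(=O)O | intermediate
15 | (4S)-4-benzyl-1,3-oxazolidin-2-one | O=C1N[C@@H](Cc2ccccc2)CO1 | starting material
16 | mixed pivalic anhydride of 14 | C=C(CO[Si](C)(C)C(C)(C)C)CC(=O)OC(=O)C(C)(C)C | intermediate
17 | (4S)-4-benzyl-3-(3-{[(tert-butyldimethylsilyl)oxy]methyl}but-3-enoyl)-1,3-oxazolidin-2-one | C=C(CO[Si](C)(C)C(C)(C)C)CC(=O)N1[C@@H](Cc2ccccc2)COC1=O | intermediate
18 | Z-dibutylboron enolate of 17 | CCCCB(CCCC)O/C(=C\C(=C)CO[Si](C)(C)C(C)(C)C)N1[C@@H](Cc2ccccc2)COC1=O | intermediate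
19 | (4S)-4-benzyl-3-[(2S,3S,4R,5S)-2-{3-[(tert-butyldimethylsilyl)oxy]prop-1-en-2-yl}-3-hydroxy-5-methyl-4-(triethylsilyloxy)dec-9-enoyl]-1,3-oxazolidin-2-one | O=C(N1[C@@H](Cc2ccccc2)COC1=O)[C@@H](C(=C)CO[Si](C)(C)C(C)(C)C)[C@H](O)[C@H](O[Si](CC)(CC)CC)[C@@H](C)CCCC=C | intermediate
20 | (2S,3S,4R,5S)-2-{3-[(tert-butyldimethylsilyl)oxy]prop-1-en-2-yl}-3-hydroxy-N-methoxy-N,5-dimethyl-4-(triethylsilyloxy)dec-9-enamide | CON(C)C(=O)[C@@H](C(=C)CO[Si](C)(C)C(C)(C)C)[C@H](O)[C@H](O[Si](CC)(CC)CC)[C@@H](C)CCCC=C | intermediate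
21 | tributyl(iodomethyl)stannane | CCCC[Sn](CCCC)(CCCC)CI | starting material
22 | (4-methoxyphenyl)methanol | COc1ccc(CO)cc1 | starting material
23 | tributyl{[(4-methoxybenzyl)oxy]methyl}stannane | CCCC[Sn](CCCC)(CCCC)COCc1ccc(OC)cc1 | intermediate
24 | [(4-methoxybenzyl)oxy]methyllithium | [Li]COCc1ccc(OC)cc1 | intermediate
25 | (3S,4S,5R,6S)-3-{3-[(tert-butyldimethylsilyl)oxy]prop-1-en-2-yl}-4-hydroxy-1-[(4-methoxybenzyl)oxy]-6-methyl-5-(triethylsilyloxy)undec-10-en-2-one | COc1ccc(COCC(=O)[C@@H](C(=C)CO[Si](C)(C)C(C)(C)C)[C@H](O)[C@H](O[Si](CC)(CC)CC)[C@@H](C)CCCC=C)cc1 | intermediate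
26 | O6-diethylboryl chelate of 25 | COc1ccc(COCC(=O)[C@@H](C(=C)CO[Si](C)(C)C(C)(C)C)[C@H](OB(CC)CC)[C@H](O[Si](CC)(CC)CC)[C@@H](C)CCCC=C)cc1 | intermediate
27 | (2R,3R,4S,5R,6S)-3-{3-[(tert-butyldimethylsilyl)oxy]prop-1-en-2-yl}-1-[(4-methoxybenzyl)oxy]-6-methyl-5-(triethylsilyloxy)undec-10-ene-2,4-diol | COc1ccc(COC[C@H](O)[C@@H](C(=C)CO[Si](C)(C)C(C)(C)C)[C@H](O)[C@H](O[Si](CC)(CC)CC)[C@@H](C)CCCC=C)cc1 | intermediate
28 | 8,9-O-(4-methoxybenzylidene) acetal of 27 with free 6-OH, (4S,5R,6S,7S,8R) | COc1ccc(C2OC[C@H](O2)[C@@H](C(=C)CO[Si](C)(C)C(C)(C)C)[C@H](O)[C@H](O[Si](CC)(CC)CC)[C@@H](C)CCCC=C)cc1 | intermediate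
29 | 6-O-TBS ether of 28, (4S,5R,6S,7R,8R) | COc1ccc(C2OC[C@H](O2)[C@@H](C(=C)CO[Si](C)(C)C(C)(C)C)[C@H](O[Si](C)(C)C(C)(C)C)[C@H](O[Si](CC)(CC)CC)[C@@H](C)CCCC=C)cc1 | intermediate
30 | (2R,3R,4S,5R,6S)-4-[(tert-butyldimethylsilyl)oxy]-3-{3-[(tert-butyldimethylsilyl)oxy]prop-1-en-2-yl}-2-[(4-methoxybenzyl)oxy]-6-methyl-5-(triethylsilyloxy)undec-10-en-1-ol | COc1ccc(CO[C@@H](CO)[C@@H](C(=C)CO[Si](C)(C)C(C)(C)C)[C@H](O[Si](C)(C)C(C)(C)C)[C@H](O[Si](CC)(CC)CC)[C@@H](C)CCCC=C)cc1 | intermediate
31 | C10 methyl ketone from 30 with free C9 alcohol, (4S,5R,6S,7R,8R) | COc1ccc(CO[C@@H](CO)[C@@H](C(=C)CO[Si](C)(C)C(C)(C)C)[C@H](O[Si](C)(C)C(C)(C)C)[C@H](O[Si](CC)(CC)CC)[C@@H](C)CCCC(C)=O)cc1 | intermediate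
32 | open-chain C9 aldehyde / C10 methyl ketone, (4S,5R,6S,7R,8R) | COc1ccc(CO[C@@H](C=O)[C@@H](C(=C)CO[Si](C)(C)C(C)(C)C)[C@H](O[Si](C)(C)C(C)(C)C)[C@H](O[Si](CC)(CC)CC)[C@@H](C)CCCC(C)=O)cc1 | intermediate
33 | (4S,5R,6S,7R,8R,9S,10R)-6-(tert-butyldimethylsilyloxy)-7-{3-[(tert-butyldimethylsilyl)oxy]prop-1-en-2-yl}-8-[(4-methoxybenzyl)oxy]-4,10-dimethyl-5-(triethylsilyloxy)cyclodecane-9,10-diol | COc1ccc(CO[C@@H]2[C@@H](C(=C)CO[Si](C)(C)C(C)(C)C)[C@H](O[Si](C)(C)C(C)(C)C)[C@H](O[Si](CC)(CC)CC)[C@@H](C)CCC[C@@](C)(O)[C@H]2O)cc1 | intermediate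
34 | 3-methylbutanoyl chloride | CC(C)CC(=O)Cl | starting material
35 | 9-O-(3-methylbutanoyl) ester of 33 | COc1ccc(CO[C@@H]2[C@@H](C(=C)CO[Si](C)(C)C(C)(C)C)[C@H](O[Si](C)(C)C(C)(C)C)[C@H](O[Si](CC)(CC)CC)[C@@H](C)CCC[C@@](C)(O)[C@H]2OC(=O)CC(C)C)cc1 | intermediate
36 | 5,12-diol from 35 (6-O-TBS, 8-O-PMB, 9-O-isovalerate, 10-OH) | COc1ccc(CO[C@@H]2[C@@H](C(=C)CO)[C@H](O[Si](C)(C)C(C)(C)C)[C@H](O)[C@@H](C)CCC[C@@](C)(O)[C@H]2OC(=O)CC(C)C)cc1 | intermediate
37 | C5 ketone / C12 enal, (4S,6S,7R,8R,9S,10R) | COc1ccc(CO[C@@H]2[C@@H](C(=C)C=O)[C@H](O[Si](C)(C)C(C)(C)C)C(=O)[C@@H](C)CCC[C@@](C)(O)[C@H]2OC(=O)CC(C)C)cc1 | intermediate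
38 | 8-hydroxy enal from 37 | O[C@@H]1[C@@H](C(=C)C=O)[C@H](O[Si](C)(C)C(C)(C)C)C(=O)[C@@H](C)CCC[C@@](C)(O)[C@H]1OC(=O)CC(C)C | intermediate
39 | C8,12-lactol (12-hydroxy, 6-O-TBS) | C=C1C(O)O[C@@H]2[C@@H]1[C@H](O[Si](C)(C)C(C)(C)C)C(=O)[C@@H](C)CCC[C@@](C)(O)[C@H]2OC(=O)CC(C)C | intermediate
40 | 6-O-TBS ether of the target | C=C1C(=O)O[C@@H]2[C@@H]1[C@H](O[Si](C)(C)C(C)(C)C)C(=O)[C@@H](C)CCC[C@@](C)(O)[C@H]2OC(=O)CC(C)C | intermediate
41 | CNP0240128.1, (4S,6S,7S,8R,9S,10R)-6,10-dihydroxy-9-(3-methylbutanoyloxy)-5-oxogermacr-11(13)-en-8,12-olide | C=C1C(=O)O[C@@H]2[C@@H]1[C@H](O)C(=O)[C@@H](C)CCC[C@@](C)(O)[C@H]2OC(=O)CC(C)C | target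

Total step count: 27. Longest linear sequence: 22 steps (steps 1–6, 11, 12, 14–27).

Steps most likely to fail

Step 21. The ten-membered ring closure may lose to simple reduction of the aldehyde or to intermolecular coupling, and the C10 centre may form in the wrong sense. The fallback makes the same C9–C10 bond by a chromium-mediated alkenyl–aldehyde coupling and installs the tertiary carbinol afterwards. It sets out from hydroxy ketone 31. Silylation of the C9 hydroxyl (TESCl, imidazole) would give the C9 triethylsilyl ether F1. Kinetic enolisation toward the methyl group and trapping (KN(SiMe3)2, PhNTf2, THF, −78 °C) would give the 2-alkenyl triflate F2. Swern oxidation, which cleaves a primary TES ether directly as in step 6, would give the aldehyde triflate F3. CrCl2 with catalytic NiCl2 in DMSO/THF at high dilution (Nozaki–Hiyama–Kishi coupling) should close the ring to the 10-methylene-9-ol F4. C9 selectivity is not assured here and would have to be checked at this stage. VO(acac)2/t-BuOOH should deliver oxygen from the face of the C9 hydroxyl to give the spiro-epoxide F5. LiEt3BH opens it at the CH2 terminus, and the route is rejoined at diol 33.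

Step 14. The organolithium may enolise or cleave the β-hydroxy amide (retro-aldol), and the β,γ-unsaturated β'-hydroxy ketone may isomerise on quench. The fallback sets C8 by addition to an aldehyde instead of by ketone reduction and sets out from Weinreb amide 20. TBSOTf/2,6-lutidine would give the 6-O-TBS Weinreb amide F6, and i-Bu2AlH at −78 °C the C8 aldehyde F7. Addition of 24 (from 23 and n-BuLi) is expected to follow the Felkin mode, since the silyl ether excludes chelation, and give the 7,8-syn alcohol F8. DDQ with 4 Å MS then closes the 8,9-acetal and the route is rejoined at 29, steps 15–17 being bypassed.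

Step 25. After loss of the PMB group the C8 hydroxyl may add across the ring to the C5 ketone instead of to the aldehyde, or the enal may be degraded by the oxidant. The fallback forms the lactone by acylation instead of lactol oxidation and sets out from 37. Chlorite oxidation (NaClO2, NaH2PO4, 2-methylbut-2-ene, t-BuOH/H2O) would give the acrylic acid F9, and DDQ in wet CH2Cl2 the 8-hydroxy acid F10. Lactonisation (2,4,6-trichlorobenzoyl chloride, Et3N, DMAP) rejoins the route at 40.

Further compounds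
F1 | step 21 | C9 triethylsilyl ether of 31 | COc1ccc(CO[C@@H](CO[Si](CC)(CC)CC)[C@@H](C(=C)CO[Si](C)(C)C(C)(C)C)[C@H](O[Si](C)(C)C(C)(C)C)[C@H](O[Si](CC)(CC)CC)[C@@H](C)CCCC(C)=O)cc1
F2 | step 21 | 2-alkenyl triflate (C10=C14 enol triflate) of F1 | COc1ccc(CO[C@@H](CO[Si](CC)(CC)CC)[C@@H](C(=C)CO[Si](C)(C)C(C)(C)C)[C@H](O[Si](C)(C)C(C)(C)C)[C@H](O[Si](CC)(CC)CC)[C@@H](C)CCCC(=C)OS(=O)(=O)C(F)(F)F)cc1
F3 | step 21 | C9 aldehyde bearing the C10 alkenyl triflate | COc1ccc(CO[C@@H](C=O)[C@@H](C(=C)CO[Si](C)(C)C(C)(C)C)[C@H](O[Si](C)(C)C(C)(C)C)[C@H](O[Si](CC)(CC)CC)[C@@H](C)CCCC(=C)OS(=O)(=O)C(F)(F)F)cc1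
F4 | step 21 | ten-membered 10-methylene-9-ol | COc1ccc(CO[C@@H]2[C@@H](C(=C)CO[Si](C)(C)C(C)(C)C)[C@H](O[Si](C)(C)C(C)(C)C)[C@H](O[Si](CC)(CC)CC)[C@@H](C)CCCC(=C)[C@H]2O)cc1
F5 | step 21 | 10,14-spiro-epoxide of F4 | COc1ccc(CO[C@@H]2[C@@H](C(=C)CO[Si](C)(C)C(C)(C)C)[C@H](O[Si](C)(C)C(C)(C)C)[C@H](O[Si](CC)(CC)CC)[C@@H](C)CCC[C@]3(CO3)[C@H]2O)cc1
F6 | step 14 | 6-O-TBS ether of Weinreb amide 20 | CON(C)C(=O)[C@@H](C(=C)CO[Si](C)(C)C(C)(C)C)[C@H](O[Si](C)(C)C(C)(C)C)[C@H](O[Si](CC)(CC)CC)[C@@H](C)CCCC=C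
F7 | step 14 | C8 aldehyde from F6 | O=C[C@@H](C(=C)CO[Si](C)(C)C(C)(C)C)[C@H](O[Si](C)(C)C(C)(C)C)[C@H](O[Si](CC)(CC)CC)[C@@H](C)CCCC=C
F8 | step 14 | 8-hydroxy 9-O-PMB adduct with 6-O-TBS | COc1ccc(COC[C@H](O)[C@@H](C(=C)CO[Si](C)(C)C(C)(C)C)[C@H](O[Si](C)(C)C(C)(C)C)[C@H](O[Si](CC)(CC)CC)[C@@H](C)CCCC=C)cc1
F9 | step 25 | C12 carboxylic acid from 37 | COc1ccc(CO[C@@H]2[C@@H](C(=C)C(=O)O)[C@H](O[Si](C)(C)C(C)(C)C)C(=O)[C@@H](C)CCC[C@@](C)(O)[C@H]2OC(=O)CC(C)C)cc1
F10 | step 25 | 8-hydroxy C12 acid | O[C@@H]1[C@@H](C(=C)C(=O)O)[C@H](O[Si](C)(C)C(C)(C)C)C(=O)[C@@H](C)CCC[C@@](C)(O)[C@H]1OC(=O)CC(C)C
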